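**Retrosynthetic overview**
- The strategy rests on ring C: the lactone carbinol C12 is bonded to bridgehead C13, which is α to C16 (the carbon of the exocyclic methylene, a latent ketone). C12–C13 is therefore an aldol bond and is cut to a spiro ring D enol silane carrying a C9 acetaldehyde arm.
- After the aldol: lactonise the 12α-hydroxyl onto the C20 ester, methylenate C16, cleave the C7/C19 methyl esters and the acetonide.
- Before the aldol: spiro ring D by double alkylation at C8 of a ring B C9 ketone with 4-bromo-2-(bromomethyl)but-1-ene; C7 by conjugate addition at C6; the C9 arm by allylation and radical deoxygenation; one ozonolysis unveils the C16 ketone and the C12 aldehyde.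
- Ring A by ring-closing metathesis on a ring B cyclopentanone made by Michael addition/allylation of an (R)-4-silyloxycyclopentenone ester; C4 methyl by enolate alkylation; 2β,3β-diol by OsO4.
- Order of ring formation: B (purchased) → A → D → C → lactone.

Key step: step 19

Remark: gibberellane numbering is used throughout (ring A C1–C5, C10; ring B C5, C6, C8, C9, C10; ring D C8, C14, C13, C16, C15; C11–C12 is the arm on C9) and α is the face of ring B that carries C20; compounds 5–8 are mixtures at C4 (5 also at C10), which is erased in step 6.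

Step 1
Reactants: 1 (R)-4-(tert-butyldimethylsilyloxy)cyclopent-2-en-1-one
Product: 2 (R)-4-(tert-butyldimethylsilyloxy)-2-iodocyclopent-2-en-1-one
Conditions: I2, pyridine, CH2Cl2, 0 °C → rt
Reagents that add atoms: iodine, II
Why: α-Iodination of the enone by pyridine addition, iodination and elimination is routine for this enone and should leave the silyloxy stereocentre (future C6) untouched.

Step 2
Reactants: 2 (R)-4-(tert-butyldimethylsilyloxy)-2-iodocyclopent-2-en-1-one
Product: 3 methyl (3R)-3-(tert-butyldimethylsilyloxy)-5-oxocyclopent-1-ene-1-carboxylate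
Conditions: CO (1 atm), MeOH, PdCl2(PPh3)2 (cat.), i-Pr2NEt, DMF, 50 °C
Reagents that add atoms: carbon monoxide, [C-]#[O+]; methanol, CO
Why: Palladium-catalysed methoxycarbonylation of the vinyl iodide (oxidative addition, CO insertion, methanolysis) should give the alkylidene β-keto ester whose ester carbon becomes C20.

Step 3
Reactants: 3 methyl (3R)-3-(tert-butyldimethylsilyloxy)-5-oxocyclopent-1-ene-1-carboxylate; 4 methyl but-3-enoate
Product: 6 ring B keto diester with 10β-allyl, 10α-CO2Me, 5α-[1-(methoxycarbonyl)prop-2-enyl] and 6β-OTBS, via Michael adduct 5 (not isolated)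
Conditions: 4, LiN(i-Pr)2, THF–DMPU, −78 °C; then 3; then allyl bromide, −78 → 0 °C
Reagents that add atoms: allyl bromide, C=CCBr
Why: In this tandem Michael addition–enolate alkylation the lithium dienolate of 4 should add through its α-carbon to C5 anti to the 6-silyloxy group, and the β-keto ester enolate should then be C-allylated at C10 anti to the new C5 substituent, setting C5 and C10.

Step 4
Reactants: 6 ring B keto diester
Product: 7 trans-fused hydrindenone (ring A cyclohex-2-ene, C9 ketone, 6β-OTBS, 10α-CO2Me, C4 CO2Me as epimers)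
Conditions: second-generation Grubbs catalyst (cat.), CH2Cl2, 40 °C
Reagents that add atoms: none
Why: Ring-closing metathesis of the C10 allyl and C4 vinyl groups should close ring A as the Δ2 cyclohexene, the trans ring fusion being already fixed by C5 and C10.

Step 5
Reactants: 7 trans-fused hydrindenone
Product: 8 C9 tert-butyldimethylsilyl enol ether (C8=C9) of 7
Conditions: t-BuMe2SiOTf, Et3N, CH2Cl2, 0 °C
Reagents that add atoms: tert-butyldimethylsilyl triflate, CC(C)(C)[Si](C)(C)OS(=O)(=O)C(F)(F)F
Why: Soft enolisation with silyl triflate and amine can only go toward C8 because C10 is quaternary, and the enol silane keeps the ketone from being enolised (with loss of the 6-silyloxy group) in the next step.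

Step 6
Reactants: 8 C9 silyl enol ether
Product: 9 the 4β-methyl 4α-methoxycarbonyl compound (C4 quaternary)
Conditions: LiN(i-Pr)2, THF, −78 °C; then MeI
Reagents that add atoms: iodomethane, CI
Why: In this ester enolate alkylation the extended enolate of the C19 ester should be methylated at C4 from the β-face, opposite the axial C20 ester on C10, giving the 4β-methyl 4α-ester.

Step 7
Reactants: 9 the 4β-methyl compound
Product: 10 ring A/B dienone (Δ2 alkene and C6=C8 enone with C9 ketone; C19 and C20 methyl esters)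
Conditions: Bu4NF, THF, 0 °C
Reagents that add atoms: none
Why: Fluoride desilylation should regenerate the C9 enolate, which expels the 6-silyloxy group by E1cB β-elimination to give the enone.

Step 8
Reactants: 10 ring A/B dienone
Product: 11 the 2β,3β-diol of 10
Conditions: OsO4 (cat.), N-methylmorpholine N-oxide, acetone–H2O, rt
Reagents that add atoms: N-methylmorpholine N-oxide, C[N+]1([O-])CCOCC1; water, O
Why: Catalytic syn-dihydroxylation should take the electron-rich Δ2 alkene rather than the enone and approach from the β-face, away from the axial C19 and C20 esters, setting C2 and C3.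

Step 9
Reactants: 11 the 2β,3β-diol
Product: 12 the 2β,3β-acetonide enone
Conditions: Me2C(OMe)2, pyridinium p-toluenesulfonate (cat.), acetone, rt
Reagents that add atoms: 2,2-dimethoxypropane, COC(C)(C)OC
Why: Acid-catalysed ketal exchange should protect the cis-diol as the acetonide.

Step 10
Reactants: 12 the acetonide enone
Product: 13 the 6β-[tris(methylthio)methyl] C9 ketone
Conditions: HC(SMe)3, n-BuLi, THF, −78 °C; then 12; then H2O
Reagents that add atoms: tris(methylthio)methane, CSC(SC)SC
Why: Conjugate addition of the tris(methylthio)methyl anion, a carboxyl anion equivalent, should occur at C6 from the β-face, trans to the C5–C4 bond, setting C6.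

Step 11
Reactants: 13 the 6β-[tris(methylthio)methyl] ketone
Product: 14 the 6β-methoxycarbonyl C9 ketone (C7, C19, C20 methyl esters; acetonide)
Conditions: HgCl2, HgO, MeOH–H2O, rt
Reagents that add atoms: methanol, CO; water, O
Why: Thiophilic methanolysis of the ortho-thioester should unmask the C7 methyl ester, HgO buffering the acid so that the acetonide is expected to survive.

Step 12
Reactants: 15 dimethyl itaconate
Product: 16 2-methylenebutane-1,4-diol
Conditions: i-Bu2AlH, CH2Cl2, −78 → 0 °C; aqueous work-up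
Reagents that add atoms: none
Why: Hydride 1,2-reduction of both esters should give the diol without touching the alkene.

Step 13
Reactants: 16 2-methylenebutane-1,4-diol
Product: 17 4-bromo-2-(bromomethyl)but-1-ene
Conditions: CBr4, PPh3, CH2Cl2, 0 °C
Reagents that add atoms: carbon tetrabromide, BrC(Br)(Br)Br
Why: The Appel reaction should convert both primary alcohols into bromides.

Step 14
Reactants: 14 the 6β-methoxycarbonyl C9 ketone; 17 4-bromo-2-(bromomethyl)but-1-ene
Product: 19 spiro ketone (ring D = C8, C15, C16, C13, C14 with 16-methylene; C14 α and C15 β at C8), via C8-monoalkylated ketone 18 (not isolated)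
Conditions: KN(SiMe3)2, THF, −78 °C; 17, −78 → 0 °C; then KN(SiMe3)2, 0 °C → rt
Reagents that add atoms: none
Why: In this spiro-annulation by double enolate alkylation the C8 enolate (the only ketone enolate possible) should first displace the allylic bromide and then close ring D by 5-exo-tet attack on the homoallylic bromide anti to the vicinal 6β-ester, so that C14 ends α and C15 β.

Step 15
Reactants: 19 spiro ketone
Product: 21 the 9-allyl 9-(methyl oxalate), via tertiary carbinol 20 (not isolated)
Conditions: allylZnBr, THF, 0 °C → rt; then ClC(O)CO2Me, 4-dimethylaminopyridine (cat.), 0 °C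
Reagents that add atoms: allylzinc bromide, C=CC[Zn]Br; methyl chlorooxoacetate, COC(=O)C(=O)Cl
Why: Allylzinc addition through a cyclic SE2′ transition state tolerates the esters and should reach the hindered C9 ketone, and the zinc alkoxide is acylated in the flask to the oxalate radical precursor (the C9 configuration here is of no consequence).

Step 16
Reactants: 21 the 9-allyl 9-(methyl oxalate)
Product: 22 the 9α-allyl 9β-H spiro triester
Conditions: Bu3SnH, AIBN (cat.), toluene, 110 °C
Reagents that add atoms: none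
Why: In this radical deoxygenation of a tertiary oxalate (Barton–McCombie type) the planar C9 radical should take hydrogen from the β-face, opposite the axial C20 ester, which sets 9β-H and leaves the allyl arm α.

Step 17
Reactants: 22 the 9α-allyl 9β-H spiro triester
Product: 23 keto aldehyde (C16 ketone in ring D, C9α-CH2CHO arm)
Conditions: O3, CH2Cl2–MeOH, −78 °C; then Me2S
Reagents that add atoms: ozone, [O-][O+]=O
Why: Ozonolysis with reductive work-up should cleave both terminal alkenes at once, unveiling the ring D ketone and the C12 aldehyde.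

Step 18
Reactants: 23 keto aldehyde
Product: 26 ring D C13=C16 triethylsilyl enol ether with the free C9 acetaldehyde arm, via phosphonium-masked keto aldehyde 24 (not isolated), via phosphonium-masked enol silane 25 (not isolated)
Conditions: PPh3, Et3SiOTf, CH2Cl2, −78 °C; then Et3N, −78 → −40 °C; then H2O
Reagents that add atoms: triethylsilyl triflate, CC[Si](CC)(CC)OS(=O)(=O)C(F)(F)F
Why: The aldehyde is first masked as its α-silyloxy phosphonium salt (which ketones do not form at −78 °C), silyl triflate/amine soft enolisation then converts the ketone into the enol silane on the less hindered C13 side (C15 is neopentyl and flanked by the 6β-ester), and water releases the aldehyde.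

Step 19
Reactants: 26 ring D triethylsilyl enol ether with C9 acetaldehyde arm
Product: 27 the 12α-hydroxy 16-ketone with rings A–D complete (C7, C19, C20 methyl esters; 2β,3β-acetonide)
Conditions: BF3·OEt2, CH2Cl2, −78 °C; then H2O
Reagents that add atoms: none
Why: BF3 binds the C12 aldehyde and C13 of the preformed enol silane attacks it through an open transition state, an intramolecular Mukaiyama aldol addition in which silicon leaves as the fluoride. Ring C closes in a 6-(enolexo)-exo-trig mode and turns the spiro bicycle into the bicyclo[3.2.1]octane. C13 can bond only on the face of ring D that carries C9, so its configuration follows from the spiro centre C8. At C12 an antiperiplanar arrangement of C=O and the enol C=C in a chair-like ring C places the oxygen axial and syn to C10, which is 12α, the epimer that can reach the C20 ester. The step needs bonding at C13 rather than C15, which the isolated enol silane fixes, and reaction at the aldehyde rather than at the esters or the acetonide, which low temperature and a monodentate Lewis acid should secure.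

Step 20
Reactants: 27 the 12α-hydroxy 16-ketone
Product: 28 the 16-oxo 20,12α-lactone (C7 and C19 methyl esters; acetonide)
Conditions: camphorsulfonic acid (cat.), toluene, 60 °C
Reagents that add atoms: none
Why: In this acid-catalysed intramolecular transesterification the axial 12α-hydroxyl is 1,3-diaxial to the C20 ester and should close the δ-lactone, acid being chosen over base to avoid retro-aldol cleavage.

Step 21
Reactants: 28 the 16-oxo 20,12α-lactone
Product: 29 the 16-methylene lactone (target as C7/C19 dimethyl ester 2,3-acetonide)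
Conditions: Ph3PCH3Br, KOt-Bu, THF, 0 °C → rt
Reagents that add atoms: methyltriphenylphosphonium bromide, C[P+](c1ccccc1)(c1ccccc1)c1ccccc1.[Br-]
Why: Wittig methylenation of the C16 ketone should be clean because the α-carbon C13 is a bridgehead, so neither epimerisation nor β-elimination of the lactone oxygen is possible.

Step 22
Reactants: 29 the 16-methylene lactone dimethyl ester
Product: 30 the C7,C19-diacid lactone 2,3-acetonide
Conditions: n-PrSLi, HMPA, rt; then dilute HCl
Reagents that add atoms: none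
Why: SN2 demethylation by thiolate in a dipolar aprotic solvent should cleave the hindered C7 and C19 methyl esters, while the lactone has no methyl to lose and recloses if opened.

Step 23
Reactants: 30 the diacid lactone acetonide
Product: 31 CNP0212122.1 (target)
Conditions: AcOH–H2O (4:1), 40 °C
Reagents that add atoms: none
Why: Mild aqueous acid hydrolysis of the acetonide should give the target without isomerising the exocyclic alkene.

**Compound list**
1 | (R)-4-(tert-butyldimethylsilyloxy)cyclopent-2-en-1-one | O=C1C=C[C@H](O[Si](C)(C)C(C)(C)C)C1 | starting material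
2 | (R)-4-(tert-butyldimethylsilyloxy)-2-iodocyclopent-2-en-1-one | O=C1C(I)=C[C@H](O[Si](C)(C)C(C)(C)C)C1 | intermediate
3 | methyl (3R)-3-(tert-butyldimethylsilyloxy)-5-oxocyclopent-1-ene-1-carboxylate | O=C1C(C(=O)OC)=C[C@H](O[Si](C)(C)C(C)(C)C)C1 | intermediate
4 | methyl but-3-enoate | C=CCC(=O)OC | starting material
5 | Michael adduct: ring B β-keto ester with 5α-[1-(methoxycarbonyl)prop-2-enyl] trans to 6β-OTBS (C4 and C10 unfixed) | O=C1C(C(=O)OC)[C@@H](C(C=C)C(=O)OC)[C@H](O[Si](C)(C)C(C)(C)C)C1 | intermediate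
6 | ring B keto diester: 10β-allyl, 10α-CO2Me, 5α side chain, 6β-OTBS (C4 epimers) | O=C1[C@@](CC=C)(C(=O)OC)[C@@H](C(C=C)C(=O)OC)[C@H](O[Si](C)(C)C(C)(C)C)C1 | intermediate
7 | trans-fused hydrindenone: ring A Δ2, C9 ketone, 6β-OTBS, 10α-CO2Me, C4 CO2Me (epimers) | O=C1[C@]2(C(=O)OC)CC=CC(C(=O)OC)[C@H]2[C@H](O[Si](C)(C)C(C)(C)C)C1 | intermediate
8 | C9 TBS enol ether (C8=C9) of 7 | CC(C)(C)[Si](C)(C)OC1=C[C@@H](O[Si](C)(C)C(C)(C)C)[C@@H]2C(C(=O)OC)C=CC[C@@]12C(=O)OC | intermediate
9 | 4β-methyl 4α-CO2Me derivative of 8 | CC(C)(C)[Si](C)(C)OC1=C[C@@H](O[Si](C)(C)C(C)(C)C)[C@@H]2[C@](C)(C(=O)OC)C=CC[C@@]12C(=O)OC | intermediate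
10 | ring A/B dienone: Δ2 alkene, C6=C8 enone with C9 ketone, 4β-Me, 4α- and 10α-CO2Me | O=C1C=C[C@@H]2[C@](C)(C(=O)OC)C=CC[C@@]12C(=O)OC | intermediate
11 | 2β,3β-diol of 10 | O=C1C=C[C@@H]2[C@](C)(C(=O)OC)[C@@H](O)[C@@H](O)C[C@@]12C(=O)OC | intermediate
12 | 2β,3β-acetonide enone | O=C1C=C[C@@H]2[C@](C)(C(=O)OC)[C@H]3OC(C)(C)O[C@H]3C[C@@]12C(=O)OC | intermediate
13 | 6β-[tris(methylthio)methyl] C9 ketone | O=C1C[C@@H](C(SC)(SC)SC)[C@@H]2[C@](C)(C(=O)OC)[C@H]3OC(C)(C)O[C@H]3C[C@@]12C(=O)OC | intermediate
14 | 6β-methoxycarbonyl C9 ketone (triester acetonide) | O=C1C[C@@H](C(=O)OC)[C@@H]2[C@](C)(C(=O)OC)[C@H]3OC(C)(C)O[C@H]3C[C@@]12C(=O)OC | intermediate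
15 | dimethyl itaconate | C=C(CC(=O)OC)C(=O)OC | starting material
16 | 2-methylenebutane-1,4-diol | C=C(CO)CCO | intermediate
17 | 4-bromo-2-(bromomethyl)but-1-ene | C=C(CBr)CCBr | intermediate
18 | C8-(4-bromo-2-methylenebutyl) ketone (C8 unfixed) | O=C1C(CC(=C)CCBr)[C@@H](C(=O)OC)[C@@H]2[C@](C)(C(=O)OC)[C@H]3OC(C)(C)O[C@H]3C[C@@]12C(=O)OC | intermediate
19 | spiro ketone: ring D with 16-methylene, C14 α and C15 β at C8, C9 ketone | O=C1[C@@]3(CC(=C)CC3)[C@@H](C(=O)OC)[C@@H]2[C@](C)(C(=O)OC)[C@H]4OC(C)(C)O[C@H]4C[C@@]12C(=O)OC | intermediate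
20 | 9-allyl 9-carbinol (drawn 9β-allyl, 9α-OH) | O[C@]1(CC=C)[C@@]3(CC(=C)CC3)[C@@H](C(=O)OC)[C@@H]2[C@](C)(C(=O)OC)[C@H]4OC(C)(C)O[C@H]4C[C@@]12C(=O)OC | intermediate
21 | 9-allyl 9-(methyl oxalate) | COC(=O)C(=O)O[C@]1(CC=C)[C@@]3(CC(=C)CC3)[C@@H](C(=O)OC)[C@@H]2[C@](C)(C(=O)OC)[C@H]4OC(C)(C)O[C@H]4C[C@@]12C(=O)OC | intermediate
22 | 9α-allyl 9β-H spiro triester with 16-methylene | C=CC[C@@H]1[C@@]3(CC(=C)CC3)[C@@H](C(=O)OC)[C@@H]2[C@](C)(C(=O)OC)[C@H]4OC(C)(C)O[C@H]4C[C@@]12C(=O)OC | intermediate
23 | keto aldehyde: C16 ketone, C9α-CH2CHO | O=CC[C@@H]1[C@@]3(CC(=O)CC3)[C@@H](C(=O)OC)[C@@H]2[C@](C)(C(=O)OC)[C@H]4OC(C)(C)O[C@H]4C[C@@]12C(=O)OC | intermediate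
24 | C12 α-(triethylsilyloxy)triphenylphosphonium triflate of 23 (C12 unfixed) | CC[Si](CC)(CC)OC(C[C@@H]1[C@@]3(CC(=O)CC3)[C@@H](C(=O)OC)[C@@H]2[C@](C)(C(=O)OC)[C@H]4OC(C)(C)O[C@H]4C[C@@]12C(=O)OC)[P+](c1ccccc1)(c1ccccc1)c1ccccc1.[O-]S(=O)(=O)C(F)(F)F | intermediate
25 | ring D C13=C16 triethylsilyl enol ether of 24 | CC[Si](CC)(CC)OC(C[C@@H]1[C@@]3(CC(O[Si](CC)(CC)CC)=CC3)[C@@H](C(=O)OC)[C@@H]2[C@](C)(C(=O)OC)[C@H]4OC(C)(C)O[C@H]4C[C@@]12C(=O)OC)[P+](c1ccccc1)(c1ccccc1)c1ccccc1.[O-]S(=O)(=O)C(F)(F)F | intermediate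
26 | aldol precursor: ring D C13=C16 triethylsilyl enol ether, C9α-CH2CHO, trimethyl ester, 2β,3β-acetonide | O=CC[C@@H]1[C@@]3(CC(O[Si](CC)(CC)CC)=CC3)[C@@H](C(=O)OC)[C@@H]2[C@](C)(C(=O)OC)[C@H]4OC(C)(C)O[C@H]4C[C@@]12C(=O)OC | intermediate
27 | 12α-hydroxy 16-ketone, rings A–D, trimethyl ester, 2β,3β-acetonide | O=C1C[C@]23C[C@H]1[C@@H](O)C[C@H]2[C@@]2(C[C@H](OC4(C)C)[C@H](O4)[C@@](C)(C(=O)OC)[C@H]2[C@@H]3C(=O)OC)C(=O)OC | intermediate
28 | 16-oxo 20,12α-lactone, C7/C19 dimethyl ester, acetonide | O=C1C[C@]23C[C@H]1[C@@H]1C[C@H]2[C@@]2(C[C@H](OC4(C)C)[C@H](O4)[C@@](C)(C(=O)OC)[C@H]2[C@@H]3C(=O)OC)C(=O)O1 | intermediate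
29 | 16-methylene 20,12α-lactone, C7/C19 dimethyl ester, acetonide | C=C1C[C@]23C[C@H]1[C@@H]1C[C@H]2[C@@]2(C[C@H](OC4(C)C)[C@H](O4)[C@@](C)(C(=O)OC)[C@H]2[C@@H]3C(=O)OC)C(=O)O1 | intermediate
30 | 16-methylene 20,12α-lactone C7,C19-diacid, acetonide | C=C1C[C@]23C[C@H]1[C@@H]1C[C@H]2[C@@]2(C[C@H](OC4(C)C)[C@H](O4)[C@@](C)(C(=O)O)[C@H]2[C@@H]3C(=O)O)C(=O)O1 | intermediate
31 | CNP0212122.1 | C=C1C[C@]23C[C@H]1[C@@H]1C[C@H]2[C@@]2(C[C@H](O)[C@H](O)[C@@](C)(C(=O)O)[C@H]2[C@@H]3C(=O)O)C(=O)O1 | target

Total step count: 23. Longest linear sequence: 21 steps (steps 1–11 and 14–23; steps 12–13 make reagent 17).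

**Steps most likely to fail**

Step 18. The masking of the aldehyde may be incomplete or may reverse before the ketone is silylated, so that the arm is enolised and silylated too, or the ring D enol silane may hydrolyse when the aldehyde is released. The fallback sets out from 23 and returns at 27. The aldehyde of 23 is reduced selectively with NaBH(OAc)3 to keto alcohol F1, which allyl chloroformate and pyridine convert into allyl carbonate F2. t-BuMe2SiOTf and Et3N give the ring D silyl enol ether carbonate F3. Zerovalent palladium (Pd(PPh3)4) with morpholine removes the carbonate under neutral conditions to give hydroxy enol silane F4. Buffered Dess–Martin oxidation gives aldehyde enol silane F5, and BF3·OEt2 closes ring C to 27.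

Step 19. Facial selectivity at the aldehyde may be poor: if the oxygen turns away from C10 (synclinal transition state), the 12β-carbinol forms, which cannot lactonise by acyl substitution. The fallback sets out from 26, through its 12-epimeric aldol product, and returns at 28. The 12β-hydroxy ketone F6 is converted with MsCl and Et3N into mesylate F7. Warming F7 in DMF with NaHCO3 lets the carbonyl oxygen of the C20 methyl ester displace the mesylate from the α-face (SN2, inversion at C12) with loss of the ester methyl, which gives lactone 28 directly.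

Step 16. Hydrogen-atom transfer to the hindered C9 radical may come from the α-face, or the crowded carbinol may resist acylation and fragmentation. The fallback sets out from 19 and returns at 23. CH2=CHMgBr with CeCl3 adds to the C9 ketone to give vinyl carbinol F8. Pyridinium chlorochromate (C5H5NH[CrO3Cl]) effects the oxidative 1,3-transposition to enal F9. One equivalent of ozone cleaves only the electron-rich ring D methylene to give keto enal F10, and hydrogenation over Pd/C adds hydrogen to C9 from the β-face to give 23.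

Further compounds
F1 | step 18 | keto alcohol (C16 ketone, C9α-CH2CH2OH) | OCC[C@@H]1[C@@]3(CC(=O)CC3)[C@@H](C(=O)OC)[C@@H]2[C@](C)(C(=O)OC)[C@H]4OC(C)(C)O[C@H]4C[C@@]12C(=O)OC
F2 | step 18 | allyl carbonate of F1 | C=CCOC(=O)OCC[C@@H]1[C@@]3(CC(=O)CC3)[C@@H](C(=O)OC)[C@@H]2[C@](C)(C(=O)OC)[C@H]4OC(C)(C)O[C@H]4C[C@@]12C(=O)OC
F3 | step 18 | ring D C13=C16 TBS enol ether allyl carbonate | C=CCOC(=O)OCC[C@@H]1[C@@]3(CC(O[Si](C)(C)C(C)(C)C)=CC3)[C@@H](C(=O)OC)[C@@H]2[C@](C)(C(=O)OC)[C@H]4OC(C)(C)O[C@H]4C[C@@]12C(=O)OC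
F4 | step 18 | hydroxy enol silane (C12 alcohol, ring D TBS enol ether) | OCC[C@@H]1[C@@]3(CC(O[Si](C)(C)C(C)(C)C)=CC3)[C@@H](C(=O)OC)[C@@H]2[C@](C)(C(=O)OC)[C@H]4OC(C)(C)O[C@H]4C[C@@]12C(=O)OC
F5 | step 18 | aldehyde enol silane (TBS analogue of 26) | O=CC[C@@H]1[C@@]3(CC(O[Si](C)(C)C(C)(C)C)=CC3)[C@@H](C(=O)OC)[C@@H]2[C@](C)(C(=O)OC)[C@H]4OC(C)(C)O[C@H]4C[C@@]12C(=O)OC
F6 | step 19 | 12β-hydroxy 16-ketone (12-epimer of 27) | O=C1C[C@]23C[C@H]1[C@H](O)C[C@H]2[C@@]2(C[C@H](OC4(C)C)[C@H](O4)[C@@](C)(C(=O)OC)[C@H]2[C@@H]3C(=O)OC)C(=O)OC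
F7 | step 19 | 12β-mesylate of F6 | O=C1C[C@]23C[C@H]1[C@H](OS(C)(=O)=O)C[C@H]2[C@@]2(C[C@H](OC4(C)C)[C@H](O4)[C@@](C)(C(=O)OC)[C@H]2[C@@H]3C(=O)OC)C(=O)OC
F8 | step 16 | 9-vinyl 9-carbinol | O[C@]1(C=C)[C@@]3(CC(=C)CC3)[C@@H](C(=O)OC)[C@@H]2[C@](C)(C(=O)OC)[C@H]4OC(C)(C)O[C@H]4C[C@@]12C(=O)OC
F9 | step 16 | enal (C9=C11–C12HO) with ring D methylene | O=CC=C1[C@@]3(CC(=C)CC3)[C@@H](C(=O)OC)[C@@H]2[C@](C)(C(=O)OC)[C@H]4OC(C)(C)O[C@H]4C[C@@]12C(=O)OC
F10 | step 16 | keto enal (C9=C11–C12HO, C16 ketone) | O=CC=C1[C@@]3(CC(=O)CC3)[C@@H](C(=O)OC)[C@@H]2[C@](C)(C(=O)OC)[C@H]4OC(C)(C)O[C@H]4C[C@@]12C(=O)OC
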